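**Remark (convention and assumptions):** briarane numbering is used throughout (C1 quaternary; C2–C10 ten-membered ring; C11–C14 ring A; C15 methyl on C1; C16 CH2O on C5; C17–C19 lactone; C18 methyl on C17; C20 epoxide CH2). In ring A, α is the face of H-10 and β the face of the C15 methyl. Formaldehyde is charged as paraformaldehyde. C11 in 16 and 18–20 and C17 in 37–38 are epimer mixtures that converge later.

## Retrosynthetic overview

1. Juncin Q ⇐ late hydroxyl-directed C11=C20 epoxidation and triacetylation ⇐ ten-membered diene carrying the 8-hydroxy-γ-lactone ⇐ Nozaki–Hiyama–Kishi closure of C7–C8, then C7–OH-directed epoxidation and SmI2 opening (C8–OH, C17–H).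
2. The C3–C7 diene comes from a Sonogashira coupling onto a C2 alkyne followed by cis-semireduction; C17–C19 comes from Claisen acylation of a propanoate at C8.
3. Ring A (C1, C10–C14, plus C20) is made in one pot from three components: a formyl dihydropyranone, a 4-alkoxyacetoacetate and formaldehyde, by Michael addition (C10–C11), aldol addition (C13–C14) and hydroxymethylation (C11–C20).
4. Enabling feature: the C12 oxygen is flanked by C11 and C13 (an acetoacetate 1,3-bis-nucleophile), C14 is a carbinol on quaternary C1, and C2–O and C8 lie 1,6 across the C1–C10 bond. They can therefore be tied as a temporary unsaturated δ-lactone (C2–O–C8(=O)–C9=C10–C1) that makes C10 electrophilic and fixes the facial course; its carbonyl later becomes C8.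
5. Ring order: temporary δ-lactone → ring A → (lactone opened) → ten-membered ring → γ-lactone → spiro-epoxide.

Key step: step 10

## Route

Step 1
Reactants: 1 3-(trimethylsilyl)prop-2-ynal; 2 1-methoxy-1-(trimethylsilyloxy)ethene
Product: 3 methyl (3R)-3-hydroxy-5-(trimethylsilyl)pent-4-ynoate
Conditions: Ti(OiPr)4 (2 mol%), 2-amino-2'-hydroxy-1,1'-binaphthyl salicylaldimine ligand (enantiomer chosen to give the 3R alcohol), 3,5-di-tert-butylsalicylic acid, Et2O, 0 °C; then 1 M HCl, THF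
Reagents that add atoms: none
Why: Catalytic enantioselective Mukaiyama aldol addition of an acetate ketene acetal, a reaction type that works well with ynals; the chiral titanium complex selects the aldehyde face and sets the carbinol that becomes C2.

Step 2
Reactants: 3 methyl (3R)-3-hydroxy-5-(trimethylsilyl)pent-4-ynoate
Product: 4 methyl (2S,3R)-3-hydroxy-2-[(4-methoxybenzyloxy)methyl]-5-(trimethylsilyl)pent-4-ynoate
Conditions: LDA (2.2 equiv), THF, −78 → −20 °C; 4-methoxybenzyl chloromethyl ether, −78 → −30 °C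
Reagents that add atoms: 4-methoxybenzyl chloromethyl ether, COc1ccc(COCCl)cc1
Why: Fráter–Seebach alkylation of the chelated lithium alkoxide–enolate dianion, the electrophile entering trans to the alkynyl group; this α-configuration is erased in step 3, so only the C1–C14 bond matters.

Step 3
Reactants: 4 methyl (2S,3R)-3-hydroxy-2-[(4-methoxybenzyloxy)methyl]-5-(trimethylsilyl)pent-4-ynoate
Product: 5 methyl (2R,3R)-3-hydroxy-2-[(4-methoxybenzyloxy)methyl]-2-methyl-5-(trimethylsilyl)pent-4-ynoate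
Conditions: LDA (2.5 equiv), THF/DMPU, −78 → −20 °C; MeI
Reagents that add atoms: iodomethane, CI
Why: Second Fráter–Seebach alkylation of the re-formed six-membered chelate; methyl iodide again enters trans to the alkynyl group, which fixes quaternary C1 with the CH2OPMB arm (future C14) cis to the alkyne.

Step 4
Reactants: 5 methyl (2R,3R)-3-hydroxy-2-[(4-methoxybenzyloxy)methyl]-2-methyl-5-(trimethylsilyl)pent-4-ynoate
Product: 6 (2R,3R)-3-hydroxy-2-[(4-methoxybenzyloxy)methyl]-2-methyl-5-(trimethylsilyl)pent-4-ynal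
Conditions: i-Bu2AlH (2.2 equiv), CH2Cl2, −78 °C; Rochelle salt
Reagents that add atoms: none
Why: Partial reduction of the hindered ester at −78 °C should stop at the aluminium hemiacetal, which is stabilised by the neighbouring aluminium alkoxide, and gives the non-enolisable neopentyl aldehyde (future C10) without touching a stereocentre.

Step 5
Reactants: 6 (2R,3R)-3-hydroxy-2-[(4-methoxybenzyloxy)methyl]-2-methyl-5-(trimethylsilyl)pent-4-ynal
Product: 7 (5R,6R)-5-[(4-methoxybenzyloxy)methyl]-5-methyl-6-[(trimethylsilyl)ethynyl]-5,6-dihydro-2H-pyran-2-one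
Conditions: Ph3P=C=C=O, toluene, 90 °C
Reagents that add atoms: (triphenylphosphoranylidene)ketene, O=C=C=P(c1ccccc1)(c1ccccc1)c1ccccc1
Why: The secondary alcohol adds to the ketene ylide to give an ester-stabilised ylide that closes by intramolecular Wittig reaction on the aldehyde; the six-membered ring enforces the cis C9=C10 alkene.

Step 6
Reactants: 7 (5R,6R)-5-[(4-methoxybenzyloxy)methyl]-5-methyl-6-[(trimethylsilyl)ethynyl]-5,6-dihydro-2H-pyran-2-one
Product: 8 (5R,6R)-5-(hydroxymethyl)-5-methyl-6-[(trimethylsilyl)ethynyl]-5,6-dihydro-2H-pyran-2-one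
Conditions: DDQ, CH2Cl2/pH 7 buffer, 0 °C
Reagents that add atoms: none
Why: Oxidative cleavage of the 4-methoxybenzyl ether by DDQ leaves the enoate, the silyl alkyne and both stereocentres untouched.

Step 7
Reactants: 8 (5R,6R)-5-(hydroxymethyl)-5-methyl-6-[(trimethylsilyl)ethynyl]-5,6-dihydro-2H-pyran-2-one
Product: 9 (5S,6R)-5-methyl-2-oxo-6-[(trimethylsilyl)ethynyl]-5,6-dihydro-2H-pyran-5-carbaldehyde (formyl cis to the alkynyl group)
Conditions: Dess–Martin periodinane, NaHCO3, CH2Cl2, 23 °C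
Reagents that add atoms: none
Why: Dess–Martin oxidation of the neopentyl alcohol gives an aldehyde (C14) that cannot enolise, so quaternary C1 is safe.

Step 8
Reactants: 10 ethyl 4-chloro-3-oxobutanoate; 11 (4-methoxyphenyl)methanol
Product: 12 ethyl 4-[(4-methoxybenzyl)oxy]-3-oxobutanoate
Conditions: NaH (2.1 equiv), THF, 0 → 23 °C
Reagents that add atoms: none
Why: Williamson etherification; the keto ester is protected as its sodium enolate while the alkoxide displaces the activated chloride.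

Step 9
Reactants: 12 ethyl 4-[(4-methoxybenzyl)oxy]-3-oxobutanoate; 13 prop-2-en-1-ol
Product: 14 prop-2-enyl 4-[(4-methoxybenzyl)oxy]-3-oxobutanoate
Conditions: DMAP (cat.), toluene, reflux with removal of EtOH
Reagents that add atoms: none
Why: DMAP-catalysed transesterification of a β-keto ester, driven by distilling off ethanol, installs the allyl ester needed for step 12.

Step 10
Reactants: 9 (5S,6R)-5-methyl-2-oxo-6-[(trimethylsilyl)ethynyl]-5,6-dihydro-2H-pyran-5-carbaldehyde; 14 prop-2-enyl 4-[(4-methoxybenzyl)oxy]-3-oxobutanoate; 15 formaldehyde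
Product: 18 trans-fused ring A/δ-lactone bicycle with C11 bearing CO2allyl and CH2OH and with C12 ketone plus 13α-OPMB plus 14α-OH, via Michael adduct 16 (not isolated), via ring A keto ester 17 (not isolated)
Conditions: LiCl (2 equiv), DBU (0.5 equiv), THF, −20 → 23 °C; then paraformaldehyde (3 equiv), 23 °C
Reagents that add atoms: none
Why: The lithium-chelated enolate of 14 adds through C11 to C10 of the unsaturated lactone (Michael addition), proton transfer gives the C13 enolate, which closes on the C14 formyl group (aldol addition), and the cyclic β-keto ester formed is hydroxymethylated at C11 by formaldehyde. The closest known reaction types are base-mediated domino Michael–aldol [3+3] annulations of γ-heteroatom-substituted β-keto esters with unsaturated carbonyl compounds, conjugate additions to 6-substituted 5,6-dihydropyran-2-ones, and the hydroxymethylation of 2-alkoxycarbonyl cycloalkanones. Ring A is closed by an intermolecular Michael addition followed by a 6-(enolendo)-exo-trig aldol addition. C10 is set by stereoelectronically axial attack on the lactone half-chair, trans to the C2 alkynyl group and anti to the axial C1 formyl group, which puts C11 cis to the C15 methyl and leads to the trans ring fusion; C13 and C14 are set by the chelated Z-enolate carrying OPMB and a lithium-bridged closed transition state, which should place OPMB equatorial and the new hydroxyl axial (trans to the methyl); C11 is not controlled and is removed in step 12. The step needs Michael addition before aldol addition, which is secured because addition of the keto ester to the α-quaternary aldehyde is reversible and cannot condense without an amine, and it needs facial selectivity at C10, which is secured by the cis formyl and alkynyl groups on the lactone.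

Step 11
Reactants: 18 trans-fused ring A/δ-lactone bicycle with C11 bearing CO2allyl and CH2OH
Product: 20 C20 acetate C14 triethylsilyl ether of 18, via C20 monoacetate 19 (not isolated)
Conditions: Ac2O (1.1 equiv), pyridine, CH2Cl2, 0 °C; then Et3SiOTf, 2,6-lutidine, −78 → −40 °C
Reagents that add atoms: acetic anhydride, CC(=O)OC(C)=O; triethylsilyl trifluoromethanesulfonate, CC[Si](CC)(CC)OS(=O)(=O)C(F)(F)F
Why: The primary C20 hydroxyl is acetylated selectively over the hindered axial C14 hydroxyl, which is then silylated with the more reactive silyl triflate; this also blocks retro-aldol cleavage and dehydration.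

Step 12
Reactants: 20 C20 acetate C14 triethylsilyl ether of 18
Product: 21 exo-methylene enone (C11=C20H2, C12 ketone, 13α-OPMB, 14α-OSiEt3)
Conditions: Pd(PPh3)4 (5 mol%), MeCN, 23 → 50 °C
Reagents that add atoms: none
Why: Palladium-catalysed decarboxylation–deacetoxylation of an allyl α-(acetoxymethyl) β-keto ester (Tsuji type): zerovalent palladium ionises the allyl ester, CO2 is lost, and the palladium enolate expels acetate to give the α-methylene ketone regiospecifically at C11.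

Step 13
Reactants: 21 exo-methylene enone
Product: 22 12α-allylic alcohol (C11=C20H2, 12α-OH, 13α-OPMB, 14α-OSiEt3)
Conditions: NaBH4, CeCl3·7H2O, MeOH, −78 °C
Reagents that add atoms: none
Why: Luche 1,2-reduction; hydride should approach C12 from the β-face because the α-face is screened by the axial C14 silyloxy group and axial H-10, giving the axial 12α-alcohol cis to the C13 ether.

Step 14
Reactants: 22 12α-allylic alcohol
Product: 23 12α,14α-bis(triethylsilyl) ether of the bicyclic lactone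
Conditions: Et3SiOTf, 2,6-lutidine, CH2Cl2, −78 °C
Reagents that add atoms: triethylsilyl trifluoromethanesulfonate, CC[Si](CC)(CC)OS(=O)(=O)C(F)(F)F
Why: Silylation of the hindered axial allylic alcohol protects it through the base and triflation steps that follow.

Step 15
Reactants: 23 12α,14α-bis(triethylsilyl) ether of the bicyclic lactone
Product: 24 9-epi-9-hydroxy lactone (C9–OH equatorial, trans to C11)
Conditions: KN(SiMe3)2, THF, −78 °C; 2-(phenylsulfonyl)-3-phenyloxaziridine; NH4Cl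
Reagents that add atoms: 2-(phenylsulfonyl)-3-phenyloxaziridine, O=S(=O)(N1OC1c1ccccc1)c1ccccc1
Why: Davis hydroxylation of the lactone potassium enolate; the oxidant should approach C9 opposite the axial C15 methyl (1,3-related), so the 9-epimer is expected and is used deliberately for the inversion in step 16.

Step 16
Reactants: 24 9-epi-9-hydroxy lactone
Product: 27 9-hydroxy lactone with natural C9 configuration (OH cis to C11 and to the C15 methyl), via C9 triflate 25 (not isolated), via C9 nitrite ester 26 (not isolated)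
Conditions: Tf2O, pyridine, CH2Cl2, −20 °C; then KNO2, 18-crown-6, DMF, 23 °C; aqueous work-up
Reagents that add atoms: potassium nitrite, [K+].[O-]N=O
Why: Lattrell–Dax inversion: SN2 displacement of the carbonyl-activated equatorial triflate by nitrite, followed by hydrolysis of the nitrite ester, gives the axial alcohol that direct hydroxylation cannot deliver.

Step 17
Reactants: 27 9-hydroxy lactone with natural C9 configuration
Product: 28 Weinreb amide diol (C8 N-methoxy-N-methylamide with free C2–OH and C9–OH)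
Conditions: MeNHOMe·HCl, i-PrMgCl, THF, −20 → 0 °C
Reagents that add atoms: N,O-dimethylhydroxylamine hydrochloride, CNOC.Cl
Why: Aminolysis of the lactone by the chloromagnesium amide opens the temporary ring and turns its carbonyl (C8) into a Weinreb amide without epimerising C9.

Step 18
Reactants: 28 Weinreb amide diol
Product: 29 2,9,13-tris(4-methoxybenzyl) ether Weinreb amide
Conditions: 2-(4-methoxybenzyloxy)-4-methylquinoline, MeOTf, MgO, PhCF3, 0 → 23 °C
Reagents that add atoms: 2-(4-methoxybenzyloxy)-4-methylquinoline, COc1ccc(COc2cc(C)c3ccccc3n2)cc1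
Why: 4-Methoxybenzyl transfer from the N-methylated quinolinium ether under neutral conditions protects both hindered alcohols; it avoids base, which would re-lactonise the hydroxy amide.

Step 19
Reactants: 30 but-2-yne-1,4-diol
Product: 31 4-[(tert-butyldiphenylsilyl)oxy]but-2-yn-1-ol
Conditions: NaH (1 equiv), THF, 0 °C; t-BuPh2SiCl
Reagents that add atoms: tert-butyl(chloro)diphenylsilane, CC(C)(C)[Si](Cl)(c1ccccc1)c1ccccc1
Why: Monosilylation of the symmetrical diol through its monosodium alkoxide.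

Step 20
Reactants: 31 4-[(tert-butyldiphenylsilyl)oxy]but-2-yn-1-ol
Product: 32 (Z)-4-[(tert-butyldiphenylsilyl)oxy]-3-iodobut-2-en-1-ol
Conditions: NaAlH2(OCH2CH2OCH3)2, THF, 0 °C; then I2, −78 → 0 °C
Reagents that add atoms: iodine, II
Why: Alkoxide-directed trans-hydroalumination of the propargylic alcohol places aluminium on the distal carbon, and iodinolysis with retention gives the Z vinyl iodide with iodine cis to the CH2OH carbon (future C4 cis to C7).

Step 21
Reactants: 29 2,9,13-tris(4-methoxybenzyl) ether Weinreb amide; 32 (Z)-4-[(tert-butyldiphenylsilyl)oxy]-3-iodobut-2-en-1-ol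
Product: 34 enyne alcohol (C3≡C4–C5(CH2OSiPh2t-Bu)=C6H–C7H2OH), via terminal alkyne 33 (not isolated)
Conditions: K2CO3, MeOH, 23 °C; concentrate; then Pd(PPh3)4 (5 mol%), CuI (10 mol%), i-Pr2NH, THF, 23 °C
Reagents that add atoms: none
Why: C-desilylation of the alkyne followed by Sonogashira coupling, which retains the vinyl iodide geometry and forms the C4–C5 bond.

Step 22
Reactants: 34 enyne alcohol
Product: 35 (3Z,5E)-dienol (both ring-cis alkenes of the target in place)
Conditions: Zn activated with Cu(OAc)2 and AgNO3, MeOH/H2O, 40 °C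
Reagents that add atoms: none
Why: cis-Selective semireduction of a conjugated enyne by activated zinc gives the Z C3=C4 alkene without over-reduction and leaves the isolated exocyclic alkene alone.

Step 23
Reactants: 35 (3Z,5E)-dienol; 36 tert-butyl propanoate
Product: 37 β-keto tert-butyl ester (C8 ketone, C17 epimers)
Conditions: LDA, 36 (4 equiv), THF, −78 °C; add 35, −78 → −40 °C; NH4Cl
Reagents that add atoms: none
Why: Claisen-type acylation of the ester lithium enolate by the Weinreb amide through a stable chelated tetrahedral intermediate forms the C8–C17 bond; excess enolate accommodates the free C7 hydroxyl.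

Step 24
Reactants: 37 β-keto tert-butyl ester
Product: 38 (2E,4Z)-dienal β-keto ester (C7 aldehyde)
Conditions: MnO2, CH2Cl2, 23 °C
Reagents that add atoms: none
Why: MnO2 oxidises only the allylic primary alcohol under neutral conditions, which preserves the cis enal geometry.

Step 25
Reactants: 38 (2E,4Z)-dienal β-keto ester
Product: 39 (Z)-enol triflate (C8–OTf cis to CO2t-Bu)
Conditions: KN(SiMe3)2 (1.05 equiv), THF, −78 °C; PhNTf2, −78 → 0 °C
Reagents that add atoms: N-phenylbis(trifluoromethanesulfonimide), O=S(=O)(N(c1ccccc1)S(=O)(=O)C(F)(F)F)C(F)(F)F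
Why: The acidic β-keto ester is deprotonated selectively in the presence of the aldehyde, and O-sulfonylation of the chelated enolate gives the Z enol triflate.

Step 26
Reactants: 39 (Z)-enol triflate
Product: 40 ten-membered (E)-γ-hydroxy enoate (C7–OH, C8=C17 bearing CO2t-Bu cis to C7)
Conditions: CrCl2 (8 equiv), NiCl2 (5 mol%), DMSO/THF, 23 °C, slow addition at high dilution
Reagents that add atoms: none
Why: Nozaki–Hiyama–Kishi reaction: nickel-catalysed formation of the alkenylchromium species from the enol triflate with retention of geometry and its 1,2-addition to the aldehyde close the ten-membered ring at C7–C8; C7 is set under substrate control in the ring-closing transition state, and a reagent-controlled correction is given among the fallbacks.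

Step 27
Reactants: 40 ten-membered (E)-γ-hydroxy enoate
Product: 42 8,17-epoxy γ-lactone (epoxide oxygen cis to C6 on the lactone), via epoxy hydroxy ester 41 (not isolated)
Conditions: t-BuOOH, n-BuLi (3 equiv of t-BuOOLi), THF, −78 → −20 °C; then 23 °C
Reagents that add atoms: tert-butyl hydroperoxide, CC(C)(C)OO
Why: Alkoxide-directed nucleophilic (Weitz–Scheffer-type) epoxidation: the C7 lithium alkoxide delivers the peroxide to the enoate face syn to C7–O in the conformer that has C7–H eclipsing the alkene (allylic 1,3-strain with the cis ester), which sets C8 relative to C7 as in the target; the alkoxide then lactonises on the tert-butyl ester on warming.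

Step 28
Reactants: 42 8,17-epoxy γ-lactone
Product: 44 8-hydroxy γ-lactone with natural C7, C8 and C17 configuration, via 17-epimer 43 (not isolated)
Conditions: SmI2 (2.5 equiv), THF/MeOH, −78 °C; then DBU, toluene, 23 → 50 °C
Reagents that add atoms: none
Why: SmI2 cleaves the Cα–O bond of the α,β-epoxy lactone and keeps the C8–O bond; protonation of the samarium enolate is expected to give the 17-epimer, which DBU equilibrates to the more stable isomer with the C18 methyl trans to C9 and cis to the C8 hydroxyl.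

Step 29
Reactants: 44 8-hydroxy γ-lactone
Product: 45 2,9,13-triol (12,14-bis-silyl ether, 16-O-silyl ether)
Conditions: DDQ (4 equiv), CH2Cl2/pH 7 buffer, 0 → 23 °C
Reagents that add atoms: none
Why: Buffered DDQ removes the three 4-methoxybenzyl ethers in one operation and leaves the silyl ethers, diene and lactone intact.

Step 30
Reactants: 45 2,9,13-triol
Product: 46 2,9,13-triacetate
Conditions: Ac2O, pyridine, DMAP (cat.), CH2Cl2, 0 → 23 °C
Reagents that add atoms: acetic anhydride, CC(=O)OC(C)=O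
Why: The three secondary alcohols are acetylated while the tertiary C8 hydroxyl does not react under these conditions.

Step 31
Reactants: 46 2,9,13-triacetate
Product: 47 12α,14α-diol (C11=C20H2, 16-O-SiPh2t-Bu retained)
Conditions: HF·pyridine, pyridine, THF, 0 °C
Reagents that add atoms: none
Why: Triethylsilyl ethers are cleaved much faster than the primary tert-butyldiphenylsilyl ether under buffered HF·pyridine, which frees the directing hydroxyls while C16 stays masked.

Step 32
Reactants: 47 12α,14α-diol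
Product: 48 16-O-(tert-butyldiphenylsilyl) juncin Q (11,20-epoxide, oxygen α)
Conditions: VO(acac)2 (5 mol%), t-BuOOH, CH2Cl2, 0 °C
Reagents that add atoms: tert-butyl hydroperoxide, CC(C)(C)OO
Why: Vanadium-catalysed hydroxyl-directed epoxidation: the 12α (and 14α) hydroxyl delivers oxygen to the α-face of the exocyclic alkene, setting C11; the diene has no free allylic hydroxyl because C16 is silylated.

Step 33
Reactants: 48 16-O-(tert-butyldiphenylsilyl) juncin Q
Product: 49 juncin Q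
Conditions: Bu4NF, AcOH (1:1), THF, 0 → 23 °C
Reagents that add atoms: none
Why: Buffered fluoride removes the primary silyl ether; the buffer suppresses acetate migration to the free 12- and 14-hydroxyls and Payne rearrangement of the epoxy alcohol.

## Compound list

1 | 3-(trimethylsilyl)prop-2-ynal | C[Si](C)(C)C#CC=O | starting material
2 | 1-methoxy-1-(trimethylsilyloxy)ethene | COC(=C)O[Si](C)(C)C | starting material
3 | methyl (3R)-3-hydroxy-5-(trimethylsilyl)pent-4-ynoate | C[Si](C)(C)C#C[C@H](O)CC(=O)OC | intermediate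
4 | methyl (2S,3R)-3-hydroxy-2-[(4-methoxybenzyloxy)methyl]-5-(trimethylsilyl)pent-4-ynoate | C[Si](C)(C)C#C[C@H](O)[C@@H](C(=O)OC)COCc1ccc(OC)cc1 | intermediate
5 | methyl (2R,3R)-3-hydroxy-2-[(4-methoxybenzyloxy)methyl]-2-methyl-5-(trimethylsilyl)pent-4-ynoate | C[Si](C)(C)C#C[C@H](O)[C@@](C(=O)OC)(C)COCc1ccc(OC)cc1 | intermediate
6 | (2R,3R)-3-hydroxy-2-[(4-methoxybenzyloxy)methyl]-2-methyl-5-(trimethylsilyl)pent-4-ynal | C[Si](C)(C)C#C[C@H](O)[C@@](C=O)(C)COCc1ccc(OC)cc1 | intermediate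
7 | (5R,6R)-5-[(4-methoxybenzyloxy)methyl]-5-methyl-6-[(trimethylsilyl)ethynyl]-5,6-dihydro-2H-pyran-2-one | C[Si](C)(C)C#C[C@H](OC(=O)C=C2)[C@@]2(C)COCc1ccc(OC)cc1 | intermediate
8 | (5R,6R)-5-(hydroxymethyl)-5-methyl-6-[(trimethylsilyl)ethynyl]-5,6-dihydro-2H-pyran-2-one | C[Si](C)(C)C#C[C@H](OC(=O)C=C2)[C@@]2(C)CO | intermediate
9 | (5S,6R)-5-methyl-2-oxo-6-[(trimethylsilyl)ethynyl]-5,6-dihydro-2H-pyran-5-carbaldehyde | C[Si](C)(C)C#C[C@H](OC(=O)C=C2)[C@@]2(C)C=O | intermediate
10 | ethyl 4-chloro-3-oxobutanoate | CCOC(=O)CC(=O)CCl | starting material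
11 | (4-methoxyphenyl)methanol | COc1ccc(CO)cc1 | starting material
12 | ethyl 4-[(4-methoxybenzyl)oxy]-3-oxobutanoate | CCOC(=O)CC(=O)COCc1ccc(OC)cc1 | intermediate
13 | prop-2-en-1-ol | C=CCO | starting material
14 | prop-2-enyl 4-[(4-methoxybenzyl)oxy]-3-oxobutanoate | C=CCOC(=O)CC(=O)COCc1ccc(OC)cc1 | intermediate
15 | formaldehyde (charged as paraformaldehyde) | C=O | starting material
16 | Michael adduct: 5-formyl-5-methyl-6-(trimethylsilylethynyl)tetrahydropyran-2-one carrying the CH(CO2allyl)C(=O)CH2OPMB chain at C10 (C11 epimers) | COc1ccc(COCC(=O)C(C(=O)OCC=C)[C@@H]2CC(=O)O[C@@H](C#C[Si](C)(C)C)[C@@]2(C)C=O)cc1 | intermediate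
17 | ring A keto ester: trans-fused bicycle, C11 CO2allyl (equatorial), C12 ketone, 13α-OPMB, 14α-OH | COc1ccc(CO[C@H]2C(=O)[C@@H](C(=O)OCC=C)[C@@H]3CC(=O)O[C@@H](C#C[Si](C)(C)C)[C@@]3(C)[C@H]2O)cc1 | intermediate
18 | trans-fused ring A/δ-lactone bicycle: C11 bearing CO2allyl and CH2OH (C11 epimers), C12 ketone, 13α-OPMB, 14α-OH | COc1ccc(CO[C@H]2C(=O)C(CO)(C(=O)OCC=C)[C@@H]3CC(=O)O[C@@H](C#C[Si](C)(C)C)[C@@]3(C)[C@H]2O)cc1 | intermediate
19 | C20 monoacetate of 18 | COc1ccc(CO[C@H]2C(=O)C(COC(C)=O)(C(=O)OCC=C)[C@@H]3CC(=O)O[C@@H](C#C[Si](C)(C)C)[C@@]3(C)[C@H]2O)cc1 | intermediate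
20 | C20 acetate, C14 triethylsilyl ether of 18 | COc1ccc(CO[C@H]2C(=O)C(COC(C)=O)(C(=O)OCC=C)[C@@H]3CC(=O)O[C@@H](C#C[Si](C)(C)C)[C@@]3(C)[C@H]2O[Si](CC)(CC)CC)cc1 | intermediate
21 | exo-methylene enone (C11=C20H2, C12 ketone, 13α-OPMB, 14α-OSiEt3) | COc1ccc(CO[C@H]2C(=O)C(=C)[C@@H]3CC(=O)O[C@@H](C#C[Si](C)(C)C)[C@@]3(C)[C@H]2O[Si](CC)(CC)CC)cc1 | intermediate
22 | 12α-allylic alcohol | COc1ccc(CO[C@H]2[C@@H](O)C(=C)[C@@H]3CC(=O)O[C@@H](C#C[Si](C)(C)C)[C@@]3(C)[C@H]2O[Si](CC)(CC)CC)cc1 | intermediate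
23 | 12α,14α-bis(triethylsilyl) ether of the bicyclic lactone | COc1ccc(CO[C@H]2[C@@H](O[Si](CC)(CC)CC)C(=C)[C@@H]3CC(=O)O[C@@H](C#C[Si](C)(C)C)[C@@]3(C)[C@H]2O[Si](CC)(CC)CC)cc1 | intermediate
24 | 9-epi-9-hydroxy lactone | COc1ccc(CO[C@H]2[C@@H](O[Si](CC)(CC)CC)C(=C)[C@@H]3[C@@H](O)C(=O)O[C@@H](C#C[Si](C)(C)C)[C@@]3(C)[C@H]2O[Si](CC)(CC)CC)cc1 | intermediate
25 | C9 triflate of 24 | COc1ccc(CO[C@H]2[C@@H](O[Si](CC)(CC)CC)C(=C)[C@@H]3[C@@H](OS(=O)(=O)C(F)(F)F)C(=O)O[C@@H](C#C[Si](C)(C)C)[C@@]3(C)[C@H]2O[Si](CC)(CC)CC)cc1 | intermediate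
26 | C9 nitrite ester (inverted) | COc1ccc(CO[C@H]2[C@@H](O[Si](CC)(CC)CC)C(=C)[C@@H]3[C@H](ON=O)C(=O)O[C@@H](C#C[Si](C)(C)C)[C@@]3(C)[C@H]2O[Si](CC)(CC)CC)cc1 | intermediate
27 | 9-hydroxy lactone, natural C9 configuration | COc1ccc(CO[C@H]2[C@@H](O[Si](CC)(CC)CC)C(=C)[C@@H]3[C@H](O)C(=O)O[C@@H](C#C[Si](C)(C)C)[C@@]3(C)[C@H]2O[Si](CC)(CC)CC)cc1 | intermediate
28 | Weinreb amide diol (free C2–OH and C9–OH) | CON(C)C(=O)[C@@H](O)[C@H]1C(=C)[C@H](O[Si](CC)(CC)CC)[C@H](OCc2ccc(OC)cc2)[C@H](O[Si](CC)(CC)CC)[C@]1(C)[C@@H](O)C#C[Si](C)(C)C | intermediate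
29 | 2,9,13-tris(4-methoxybenzyl) ether Weinreb amide | CON(C)C(=O)[C@@H](OCc2ccc(OC)cc2)[C@H]1C(=C)[C@H](O[Si](CC)(CC)CC)[C@H](OCc2ccc(OC)cc2)[C@H](O[Si](CC)(CC)CC)[C@]1(C)[C@@H](OCc2ccc(OC)cc2)C#C[Si](C)(C)C | intermediate
30 | but-2-yne-1,4-diol | OCC#CCO | starting material
31 | 4-[(tert-butyldiphenylsilyl)oxy]but-2-yn-1-ol | OCC#CCO[Si](c1ccccc1)(c1ccccc1)C(C)(C)C | intermediate
32 | (Z)-4-[(tert-butyldiphenylsilyl)oxy]-3-iodobut-2-en-1-ol | OC/C=C(I)/CO[Si](c1ccccc1)(c1ccccc1)C(C)(C)C | intermediate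
33 | terminal alkyne from 29 | CON(C)C(=O)[C@@H](OCc2ccc(OC)cc2)[C@H]1C(=C)[C@H](O[Si](CC)(CC)CC)[C@H](OCc2ccc(OC)cc2)[C@H](O[Si](CC)(CC)CC)[C@]1(C)[C@@H](OCc2ccc(OC)cc2)C#C | intermediate
34 | enyne alcohol | CON(C)C(=O)[C@@H](OCc2ccc(OC)cc2)[C@H]1C(=C)[C@H](O[Si](CC)(CC)CC)[C@H](OCc2ccc(OC)cc2)[C@H](O[Si](CC)(CC)CC)[C@]1(C)[C@@H](OCc2ccc(OC)cc2)C#C/C(CO[Si](c2ccccc2)(c2ccccc2)C(C)(C)C)=C\CO | intermediate
35 | (3Z,5E)-dienol | CON(C)C(=O)[C@@H](OCc2ccc(OC)cc2)[C@H]1C(=C)[C@H](O[Si](CC)(CC)CC)[C@H](OCc2ccc(OC)cc2)[C@H](O[Si](CC)(CC)CC)[C@]1(C)[C@@H](OCc2ccc(OC)cc2)/C=C\C(CO[Si](c2ccccc2)(c2ccccc2)C(C)(C)C)=C/CO | intermediate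
36 | tert-butyl propanoate | CCC(=O)OC(C)(C)C | starting material
37 | β-keto tert-butyl ester (C17 epimers) | CC(C)(C)OC(=O)C(C)C(=O)[C@@H](OCc2ccc(OC)cc2)[C@H]1C(=C)[C@H](O[Si](CC)(CC)CC)[C@H](OCc2ccc(OC)cc2)[C@H](O[Si](CC)(CC)CC)[C@]1(C)[C@@H](OCc2ccc(OC)cc2)/C=C\C(CO[Si](c2ccccc2)(c2ccccc2)C(C)(C)C)=C/CO | intermediate
38 | dienal β-keto ester (C17 epimers) | CC(C)(C)OC(=O)C(C)C(=O)[C@@H](OCc2ccc(OC)cc2)[C@H]1C(=C)[C@H](O[Si](CC)(CC)CC)[C@H](OCc2ccc(OC)cc2)[C@H](O[Si](CC)(CC)CC)[C@]1(C)[C@@H](OCc2ccc(OC)cc2)/C=C\C(CO[Si](c2ccccc2)(c2ccccc2)C(C)(C)C)=C/C=O | intermediate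
39 | (Z)-enol triflate dienal | CC(C)(C)OC(=O)/C(C)=C(\OS(=O)(=O)C(F)(F)F)[C@@H](OCc2ccc(OC)cc2)[C@H]1C(=C)[C@H](O[Si](CC)(CC)CC)[C@H](OCc2ccc(OC)cc2)[C@H](O[Si](CC)(CC)CC)[C@]1(C)[C@@H](OCc2ccc(OC)cc2)/C=C\C(CO[Si](c2ccccc2)(c2ccccc2)C(C)(C)C)=C/C=O | intermediate
40 | ten-membered (E)-γ-hydroxy enoate | COc1ccc(CO[C@H]2[C@@H](O[Si](CC)(CC)CC)C(=C)[C@@H]3[C@H](OCc4ccc(OC)cc4)/C(=C(\C)C(=O)OC(C)(C)C)[C@@H](O)/C=C(CO[Si](c4ccccc4)(c4ccccc4)C(C)(C)C)\C=C/[C@H](OCc4ccc(OC)cc4)[C@@]3(C)[C@H]2O[Si](CC)(CC)CC)cc1 | intermediate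
41 | epoxy hydroxy ester | COc1ccc(CO[C@H]2[C@@H](O[Si](CC)(CC)CC)C(=C)[C@@H]3[C@H](OCc4ccc(OC)cc4)[C@@]5(O[C@@]5(C)C(=O)OC(C)(C)C)[C@@H](O)/C=C(CO[Si](c4ccccc4)(c4ccccc4)C(C)(C)C)\C=C/[C@H](OCc4ccc(OC)cc4)[C@@]3(C)[C@H]2O[Si](CC)(CC)CC)cc1 | intermediate
42 | 8,17-epoxy γ-lactone | COc1ccc(CO[C@H]2[C@@H](O[Si](CC)(CC)CC)C(=C)[C@@H]3[C@H](OCc4ccc(OC)cc4)[C@@]56O[C@@]6(C)C(=O)O[C@H]5/C=C(CO[Si](c4ccccc4)(c4ccccc4)C(C)(C)C)\C=C/[C@H](OCc4ccc(OC)cc4)[C@@]3(C)[C@H]2O[Si](CC)(CC)CC)cc1 | intermediate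
43 | 17-epi 8-hydroxy γ-lactone | COc1ccc(CO[C@H]2[C@@H](O[Si](CC)(CC)CC)C(=C)[C@@H]3[C@H](OCc4ccc(OC)cc4)[C@@]5(O)[C@H](/C=C(CO[Si](c4ccccc4)(c4ccccc4)C(C)(C)C)\C=C/[C@H](OCc4ccc(OC)cc4)[C@@]3(C)[C@H]2O[Si](CC)(CC)CC)OC(=O)[C@H]5C)cc1 | intermediate
44 | 8-hydroxy γ-lactone (natural C7, C8, C17; 2,9,13-tris-PMB, 12,14-bis-SiEt3, 16-O-SiPh2t-Bu) | COc1ccc(CO[C@H]2[C@@H](O[Si](CC)(CC)CC)C(=C)[C@@H]3[C@H](OCc4ccc(OC)cc4)[C@@]5(O)[C@H](/C=C(CO[Si](c4ccccc4)(c4ccccc4)C(C)(C)C)\C=C/[C@H](OCc4ccc(OC)cc4)[C@@]3(C)[C@H]2O[Si](CC)(CC)CC)OC(=O)[C@@H]5C)cc1 | intermediate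
45 | 2,9,13-triol | O[C@H]1[C@@H](O[Si](CC)(CC)CC)C(=C)[C@@H]2[C@H](O)[C@@]3(O)[C@H](/C=C(CO[Si](c4ccccc4)(c4ccccc4)C(C)(C)C)\C=C/[C@H](O)[C@@]2(C)[C@H]1O[Si](CC)(CC)CC)OC(=O)[C@@H]3C | intermediate
46 | 2,9,13-triacetate | CC(=O)O[C@H]1[C@@H](O[Si](CC)(CC)CC)C(=C)[C@@H]2[C@H](OC(C)=O)[C@@]3(O)[C@H](/C=C(CO[Si](c4ccccc4)(c4ccccc4)C(C)(C)C)\C=C/[C@H](OC(C)=O)[C@@]2(C)[C@H]1O[Si](CC)(CC)CC)OC(=O)[C@@H]3C | intermediate
47 | 12α,14α-diol (C11=C20H2, 16-O-SiPh2t-Bu) | CC(=O)O[C@H]1[C@@H](O)C(=C)[C@@H]2[C@H](OC(C)=O)[C@@]3(O)[C@H](/C=C(CO[Si](c4ccccc4)(c4ccccc4)C(C)(C)C)\C=C/[C@H](OC(C)=O)[C@@]2(C)[C@H]1O)OC(=O)[C@@H]3C | intermediate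
48 | 16-O-(tert-butyldiphenylsilyl) juncin Q | CC(=O)O[C@H]1[C@@H](O)[C@]2(CO2)[C@@H]2[C@H](OC(C)=O)[C@@]3(O)[C@H](/C=C(CO[Si](c4ccccc4)(c4ccccc4)C(C)(C)C)\C=C/[C@H](OC(C)=O)[C@@]2(C)[C@H]1O)OC(=O)[C@@H]3C | intermediate
49 | juncin Q | CC(=O)O[C@H]1[C@@H](O)[C@]2(CO2)[C@@H]2[C@H](OC(C)=O)[C@@]3(O)[C@H](/C=C(CO)\C=C/[C@H](OC(C)=O)[C@@]2(C)[C@H]1O)OC(=O)[C@@H]3C | target

## Step count and risks

Total step count: 33. Longest linear sequence: 29 (steps 1–7, 10–18, 21–33).

**Step 10.** The keto ester carbanion may add to the formyl group instead of to C10, or the conjugate addition next to the quaternary centre may be too slow, so the cascade may stall or close in the wrong order, and facial selectivity at C10 or C14 may be poor. Fallback: set out from alcohol 8 and separate the two bond formations. Silylation (Et3SiCl, imidazole) gives (5R,6R)-5-methyl-5-[(triethylsilyloxy)methyl]-6-[(trimethylsilyl)ethynyl]-5,6-dihydro-2H-pyran-2-one F1. Conjugate addition of 14 (Cs2CO3, MeCN), with no aldehyde present, gives the silyl-protected Michael adduct F2. Swern oxidation, which converts primary triethylsilyl ethers directly into aldehydes, gives 16; this is closed with LiCl/DBU and hydroxymethylated as in step 10, and the route is rejoined at 18.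

**Step 26.** Ring closure may lose to oligomerisation, and the carbonyl addition may show poor facial selectivity at C7. Fallback: from 40 obtained as a C7 epimer mixture, MnO2 oxidation of the doubly allylic alcohol gives the macrocyclic cross-conjugated dienone F3. Corey–Bakshi–Shibata reduction (oxazaborolidine, BH3·SMe2) then sets C7 under reagent control and returns 40.

**Step 27.** Oxygen transfer to the tetrasubstituted enoate may be slow or go to the wrong face, or the ester may lactonise to the butenolide before epoxidation and lose the directing group. Fallback: from 40, i-Bu2AlH reduces the tert-butyl ester to the allylic 1,4-diol F4. Sharpless asymmetric epoxidation (Ti(OiPr)4, diethyl tartrate, t-BuOOH) of the primary allylic alcohol gives the epoxy diol F5 under reagent control. NaAlH2(OCH2CH2OCH3)2 opens the 2,3-epoxy alcohol at C17 by internal hydride delivery with inversion, giving the triol F6 with the tertiary C8 alcohol and the natural C17 configuration. Oxidative lactonisation of the 1,4-diol (TEMPO, PhI(OAc)2) returns 44.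

## Further compounds

F1 | step 10 | (5R,6R)-5-methyl-5-[(triethylsilyloxy)methyl]-6-[(trimethylsilyl)ethynyl]-5,6-dihydro-2H-pyran-2-one | C[Si](C)(C)C#C[C@H](OC(=O)C=C2)[C@@]2(C)CO[Si](CC)(CC)CC
F2 | step 10 | silyl-protected Michael adduct (C14 as CH2OSiEt3, C11 epimers) | COc1ccc(COCC(=O)C(C(=O)OCC=C)[C@@H]2CC(=O)O[C@@H](C#C[Si](C)(C)C)[C@@]2(C)CO[Si](CC)(CC)CC)cc1
F3 | step 26 | macrocyclic cross-conjugated dienone (C7 ketone) | COc1ccc(CO[C@H]2[C@@H](O[Si](CC)(CC)CC)C(=C)[C@@H]3[C@H](OCc4ccc(OC)cc4)/C(=C(\C)C(=O)OC(C)(C)C)C(=O)/C=C(CO[Si](c4ccccc4)(c4ccccc4)C(C)(C)C)\C=C/[C@H](OCc4ccc(OC)cc4)[C@@]3(C)[C@H]2O[Si](CC)(CC)CC)cc1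
F4 | step 27 | macrocyclic allylic 1,4-diol (C19 as CH2OH, C7–OH) | COc1ccc(CO[C@H]2[C@@H](O[Si](CC)(CC)CC)C(=C)[C@@H]3[C@H](OCc4ccc(OC)cc4)/C(=C(\C)CO)[C@@H](O)/C=C(CO[Si](c4ccccc4)(c4ccccc4)C(C)(C)C)\C=C/[C@H](OCc4ccc(OC)cc4)[C@@]3(C)[C@H]2O[Si](CC)(CC)CC)cc1
F5 | step 27 | 8,17-epoxy diol | COc1ccc(CO[C@H]2[C@@H](O[Si](CC)(CC)CC)C(=C)[C@@H]3[C@H](OCc4ccc(OC)cc4)[C@@]5(O[C@@]5(C)CO)[C@@H](O)/C=C(CO[Si](c4ccccc4)(c4ccccc4)C(C)(C)C)\C=C/[C@H](OCc4ccc(OC)cc4)[C@@]3(C)[C@H]2O[Si](CC)(CC)CC)cc1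
F6 | step 27 | 7,8,19-triol (C17–H natural) | COc1ccc(CO[C@H]2[C@@H](O[Si](CC)(CC)CC)C(=C)[C@@H]3[C@H](OCc4ccc(OC)cc4)[C@](O)([C@@H](C)CO)[C@@H](O)/C=C(CO[Si](c4ccccc4)(c4ccccc4)C(C)(C)C)\C=C/[C@H](OCc4ccc(OC)cc4)[C@@]3(C)[C@H]2O[Si](CC)(CC)CC)cc1
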